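All runs are simulated for an exercise; the scatter is artificial.

The question for Sunday's and Wednesday's flasks was which product holds most of the starting material at the end, and how much, when the charges are equal and the temperatures differ.

| flask | starting material | partner | temperature | remark | time |
|---|---|---|---|---|---|
| north-east | 0.25 M | 0.40 M | 106 °C | run made earlier |  |
| north-west | 1 M | 0.40 M | 120 °C | run made earlier |  |
| Sunday's | 0.50 M | 0.400 M | 100 °C |  | 4.0 min |
| Wednesday's | 0.50 M | 0.400 M | 125 °C |  | 4.0 min |

north-east run (percent of the starting material charged)

| time / min | side product / % | over-reaction product / % | starting material / % | target / % | intermediate / % |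
|---|---|---|---|---|---|
| 1.00 | 0 | 12.9 | 0.5 | 15.2 | 71.2 |
| 2.00 | 0.1 | 29.0 | 0.6 | 15.9 | 55.2 |
| 3.00 | 0 | 40.0 | 0 | 14.5 | 46.1 |
| 4.00 | 0.3 | 47.3 | 0 | 12.4 | 40.1 |

north-west run (percent of the starting material charged)

| time / s | side product / % | over-reaction product / % | starting material / % | target / % | intermediate / % |
|---|---|---|---|---|---|
| 10.0 | 0 | 2.5 | 0 | 9.7 | 88.0 |
| 15.0 | 0 | 4.2 | 1.0 | 11.4 | 84.0 |
| 30.0 | 0 | 8.1 | 0 | 14.4 | 77.0 |
| 80.0 | 0.1 | 11.4 | 0.2 | 15.6 | 72.7 |

(each reading ± 0.3 percentage points)

- which of these there is most of at the end, counted by the starting material in it, Sunday's (intermediate / side product / over-reaction product / target)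
- which of these there is most of at the end, counted by the starting material in it, Wednesday's (intermediate / side product / over-reaction product / target)
- the largest of these amounts at the end, in percent of the starting material charged, Sunday's
- the largest of these amounts at the end, in percent of the starting material charged, Wednesday's

- percentages count the starting material that a species holds: one side product counts as two

In the north-west run the starting material read 0% at 10.0 s although partner was short, so I took the first step to need no partner, with intermediate then taking up one partner to give target and target taking up another to give over-reaction product. That ledger held: at 80.0 s the partner used, one for each target and two for each over-reaction product, read 38.4% of the starting material against 40.0% charged. Since intermediate, target and over-reaction product share the charge, intermediate is the whole charge less the mean of partner used and target. With 0.800 equivalents of partner and target taken from its flat top, read as 15.6%, this gave 52.2% for both flasks. I called this the stall level, the intermediate standing once partner, the limiting reagent of the later steps, has gone, and it needs no clock.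

My second way was a clock: I counted lifetimes of partner. By the ledger, its logarithm fell at 0.270 min⁻¹ in the north-east run and 2.97 min⁻¹ in the north-west run. Taking that rate in proportion to the starting material charged, the hotter run was faster by a factor 2.75. Extended straight in temperature, this put 1.40 lifetimes into Sunday's flask and 8.53 into Wednesday's. Wednesday's flask kept 0.0197% of its partner by this clock, so the clock told me that the stall level applied there, but its figure of 52.2% was no separate check on that level, since it rested on the same equivalents and the same target. Sunday's flask kept 24.7%, which gave 62.1%, more than the stall level. There the stall level was the one that cheated, because Sunday's flask had fewer lifetimes than Wednesday's and had not reached it.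

The forecast named intermediate for both flasks, with 60% for Sunday's, a little below my figure, and 51.3% for Wednesday's, saying “partner is not quite exhausted by 4 min” of Sunday's.

Sunday's flask gave intermediate at 59.7%. Wednesday's flask gave intermediate at 51.6%.

    starting material + target → side product (k = 0.0430 L mol⁻¹ s⁻¹, Ea = 79.0 kJ mol⁻¹)
    partner + intermediate → target (k = 0.0110 L mol⁻¹ s⁻¹, Ea = 79.0 kJ mol⁻¹)
    starting material → intermediate (k = 1.10 s⁻¹, Ea = 95.0 kJ mol⁻¹)
    partner + target → over-reaction product (k = 0.0440 L mol⁻¹ s⁻¹, Ea = 72.0 kJ mol⁻¹)
    (constants at 100 °C)

Wednesday's flask stood beside its stall level of 52.2% with 0.0587% of its partner left at 4.00 min, when the half-life of intermediate by its step with partner was 15 h, far longer than the 4.0 min allowed. For the neighbour holding 0.12 M of starting material and 3.33 equiv of partner, the stall level falls below zero, to −74.5%, and that flask ended with 43.5% of its partner left and 4.89% of intermediate.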